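The rate constants were chosen freely; what happens was integrated by code.

Choosing a vessel for making Z from Q, two colleagues disagree on which set-up to run.

    Z → J (k1 = 0.784 h⁻¹)
    E ⇌ L (K2 = 0.53, k2 = 0.678 h⁻¹)
    Z → E (k3 = 0.180 h⁻¹)
    Q + X → Z + D (k4 = 3.19 M⁻¹ h⁻¹)

| flask | Q | X | time | remark |
|---|---|---|---|---|
| grey | 0.20 M (fed, over 2.00 h) | 1.30 equiv | 2.5 h | all but Q at the start; Q goes in evenly over 2.00 h, the run ends at 2.5 h |
| green | 0.20 M | 1.30 equiv |  | one stirred flow tank at steady state, fed with the mixture as stated, mean residence time 12.5 h |
| teal | 0.20 M | 1.30 equiv |  | one stirred flow tank at steady state, fed with the mixture as stated, mean residence time 2.5 h |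
| amber | 0.20 M | 1.30 equiv | 2.5 h | everything together in a closed stirred flask, run for 2.5 h |

- the stated concentrations are those of everything mixed, before any reaction; amounts are the same in each set-up
- the feed brings no volume worth counting
- run time (grey): 2.5 h

1. the set-up with the highest amount of Z at the outlet or at the end, in percent of the Q put in ("none" if the first two lie within 2 percentage points) (grey / green / teal / amber / none)
2. amount of Z at the outlet or at the end, in percent of the Q put in, grey
3. amount of Z at the outlet or at the end, in percent of the Q put in, green
4. amount of Z at the outlet or at the end, in percent of the Q put in, teal
5. amount of Z at the outlet or at the end, in percent of the Q put in, amber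

Amounts below are fractions of the Q charge. Q is the limiting reagent, and each Q consumed gives one Z.

The first colleague counts conversion: the vessel that consumes the most Q should hold the most Z. Treating Q as pseudo-first-order with X held at its charge, she gets a time constant of 1.21 h. Amber then keeps 12.7% of its Q, and green stays 12.5 h against 2.5 h, so she votes for green.

The second counts age. Z is a first-order lag with two drains, the steps to J and to E, so it has a memory time of 1.04 h, one over the sum of those two constants.

I side with him and reckon by hand. A tank balance gives Z as converted fraction times a survival share, one over one plus residence time divided by memory time. That share is 7.66% for green and 29.3% for teal, and each is the fraction of Z at full conversion. In grey, if Q reacted as it entered, integrating the steady feed through the lag gives memory time over dosing time, times one minus the exponential of minus their inverse ratio, then decay over the undosed time: 27.4%. Amber, with made and lost each first order, gives 22.1%, less than grey.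

The forecast also takes the age side, but with its own numbers, lower than mine for grey and amber: grey best, at 24% grey, 18.3% amber, 16% teal and 6.1% green, since “what counts is how recently it was formed”.

The simulation gives grey best, with 24.0% grey, 18.3% amber, 16.0% teal and 6.13% green.

Green leaves 20.0% of its Q and teal 45.4%, so green has converted more yet holds less Z. Converted fraction times survival share gives 16.0% for teal and, on the second tank, 6.13% for green. The step from Z to J is part of the reason for green's low Z: with that step struck out, green rises from 6.13% to 24.6%, still less than grey with the same step struck out, at 47.1%.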